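Decide first what you will hold still, and hold the ligand still, because then the exchanges become simple clocks (pseudo-first-order steps).

| flask | starting complex | incoming ligand | remark | time |
|---|---|---|---|---|
| blue | 0.020 M | 0.010 M | run made earlier |  |
| ochre | 0.020 M | 0.13 M | run made earlier |  |
| larch | 0.020 M | 0.0200 M |  | 4.0 min |
| ash | 0.020 M | 0.0400 M |  | 4.0 min |
| alder | 0.020 M | 0.0800 M |  | 4.0 min |
| maple | 0.020 M | 0.200 M |  | 4.0 min |

- blue (time / s: complex with two exchanged / %): 30.0: 0.9; 60.0: 0.8; 90.0: 0.6; 120: 1.2
- ochre (time / s: complex with two exchanged / %): 15.0: 6.8; 40.0: 26.5; 80.0: 46.1; 120: 48.4

(readings scatter by 0.5 percentage points)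

- steps that have been proposed: starting complex + incoming ligand -> leaving ligand + complex with one exchanged; complex with two exchanged -> over-reaction product; complex with one exchanged + incoming ligand -> leaving ligand + complex with two exchanged
- "hardly changes" means that all values lie within two and a half points (for a concentration: within two and a half percent of the largest)

* amount of complex with two exchanged at the end, in percent of the starting complex charged for larch, ash, alder, maple, in this order
* the course of these numbers from the first flask to the last (rises all the way / rises, then falls / falls, then rises / hardly changes / falls all the way)

Let X be the ligand concentration, t the time, and Y the fraction of the charged complex standing as complex with two exchanged. Let g be the exchange constant, one constant standing for both exchanges, read from the early rise of Y while X is nearly frozen. Two steps in series start as a square law: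

Y = (g X t)^2 / 2

There are two ways to g. Ochre, at its first reading, gives

g = 0.189 M⁻¹ s⁻¹

and blue, at its last reading, gives

g = 0.129 M⁻¹ s⁻¹

They part, with blue lower. Blue is the one that cheats, because it carries a quarter of the ligand that both exchanges on all the complex need, while ochre carries 3.25 times that amount. So you keep the ochre value.

The clock of a flask is then 1/(g X), which for ochre is 40.7 s. The rise of ochre has nearly stopped by 120 s, which is 2.95 clocks. My own reckoning counts the clocks each flask has run at its end, with X as charged:

larch 0.908, ash 1.82, alder 3.63, maple 9.08

Larch and ash end with fewer charged clocks than ochre's 2.95, alder ends with more, and maple ends with more still. I therefore expect the row to rise and then fall. Larch is the weak point, since it holds 0.0200 M of ligand against the 0.0400 M that both exchanges need, so its clock cannot stay frozen.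

The forecast gave 5%, 21%, 32% and 28%, rises, then falls, with maple “formed fast, then mostly decayed”.

The flasks give 7.31%, 18.4%, 30.5% and 23.1%: rises, then falls.

    starting complex + incoming ligand → leaving ligand + complex with one exchanged (k = 0.200 M⁻¹ s⁻¹)
    complex with two exchanged → over-reaction product (k = 0.00790 s⁻¹)
    complex with one exchanged + incoming ligand → leaving ligand + complex with two exchanged (k = 0.260 M⁻¹ s⁻¹)

In larch the clock stretches from 4.41 min at the charge to 11.4 min with 39% of the ligand left at 4.00 min, and there complex with two exchanged is made 1.05 times as fast as it is used up, a near standstill at 7.31% after 0.908 charged clocks. Maple still holds 80.7% of its ligand at 2.00 min, and the clock taken at the mean of the charge and that amount leaves 1.66% of the starting complex, where the flask holds 1.60%.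

The earlier runs and the new flask come from a simulation from invented constants, and the scatter is random.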